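**Retrosynthetic overview**
1. Feature: in the eight-membered ring the acetoxy carbon (C1) and the side-chain carbon (C8) are adjacent sp3 atoms with cis substituents, while C2–C7 can all be sp2 (C6=C7 being the butenolide alkene); this is the product pattern of an 8π electrocyclisation.
2. Target 20 ⇐ acetylation, hydroxyl-directed hydrogenation of C2=C3 (sets C3) and methylene transfer to C4=C5 (cyclopropane, third ring) from cyclooctatriene 16.
3. 16 ⇐ tetraene 15 by thermal conrotatory 8π closure (C1–C8 bond, eight-membered ring, second ring; C1 and C8 set); 15 ⇐ terminal alkyne 14 + acetic acid (Z-enol acetate).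
4. 14 ⇐ dialkylidene lactone (first ring) by Stille coupling (C6–C7) and lactonisation of vinyl iodide 6 with α-stannyl enoate 11.
5. 6 ⇐ (Z)-3-methylpent-2-en-4-yn-1-ol 1 (C3=C4 geometry bought in); 11 ⇐ (R)-citronellal 7 (side-chain centre).

Key step: step 10

Locants: C1–C8 are the tetraene carbons and keep their numbers in the eight-membered ring (C1 acetoxy, C3 methyl, C6 lactone CH2O, C7 lactone C=O, C8 side chain); "side chain" is (2R)-6-methylhept-5-en-2-yl; CIP descriptors of ring compounds refer to these locants.
Assumption: 1 is taken as purchased as the single Z isomer; if only the E/Z mixture is at hand, the isomers are separated by distillation before step 1.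

**Route**

Step 1
Reactants: 1 (Z)-3-methylpent-2-en-4-yn-1-ol
Product: 3 (Z)-3-methyl-5-(trimethylsilyl)pent-2-en-4-yn-1-ol, via bis-silyl ether 2 (not isolated)
Conditions: n-BuLi (2.1 equiv), THF, −78 °C; Me3SiCl (2.2 equiv), −78 °C → rt; then 1 M HCl, rt
Reagents that add atoms: chlorotrimethylsilane, SMILES C[Si](C)(C)Cl
Why: Double deprotonation and silylation at oxygen and at the acetylide carbon (C-silylation of an alkyne), followed by acid cleavage of the labile O–Si bond only, caps the terminal alkyne for the later copper-assisted coupling without touching the Z alkene.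

Step 2
Reactants: 3 (Z)-3-methyl-5-(trimethylsilyl)pent-2-en-4-yn-1-ol
Product: 4 (Z)-3-methyl-5-(trimethylsilyl)pent-2-en-4-ynal
Conditions: MnO2 (excess), CH2Cl2, rt
Reagents that add atoms: none
Why: Allylic alcohol oxidation on MnO2 is neutral and heterogeneous, so the (Z)-enal should form without Z to E isomerisation.

Step 3
Reactants: 4 (Z)-3-methyl-5-(trimethylsilyl)pent-2-en-4-ynal
Product: 5 ethyl (2Z,4Z)-2-iodo-5-methyl-7-(trimethylsilyl)hepta-2,4-dien-6-ynoate
Conditions: Ph3P=CHCO2Et, N-iodosuccinimide, CH2Cl2, −20 °C; then 4, −20 °C → rt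
Reagents that add atoms: ethyl (triphenylphosphoranylidene)acetate, SMILES CCOC(=O)C=P(c1ccccc1)(c1ccccc1)c1ccccc1; N-iodosuccinimide, SMILES O=C1CCC(=O)N1I
Why: Wittig olefination with the ester-stabilised iodo ylide made in the flask places the dienyl residue trans to the ester and therefore cis to iodine, which is the C5=C6 geometry needed once iodine is replaced by C7 (any minor 2E isomer is removed by chromatography).

Step 4
Reactants: 5 ethyl (2Z,4Z)-2-iodo-5-methyl-7-(trimethylsilyl)hepta-2,4-dien-6-ynoate
Product: 6 (2Z,4Z)-2-iodo-5-methyl-7-(trimethylsilyl)hepta-2,4-dien-6-yn-1-ol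
Conditions: i-Bu2AlH (2.3 equiv), CH2Cl2, −78 °C; aq. potassium sodium tartrate work-up
Reagents that add atoms: none
Why: Hydride reduction of the enoate to the primary allylic alcohol at low temperature leaves the vinyl iodide, the silylalkyne and both alkene geometries intact.

Step 5
Reactants: 7 (R)-citronellal
Product: 9 (R)-3,7-dimethyloct-6-en-1-yne, via alkenyl nonaflate 8 (not isolated)
Conditions: C4F9SO2F, P2-Et phosphazene base (2.5 equiv), DMF, −30 °C → rt
Reagents that add atoms: none
Why: O-Sulfonylation of the aldehyde enolate gives alkenyl nonaflate 8 and a second equivalent of base effects vinylic E2 elimination to the terminal alkyne (aldehyde-to-alkyne conversion without change of chain length); the basic medium avoids the acid-induced carbonyl-ene cyclisation of citronellal and the base is too weak to deprotonate the propargylic C–H, so the C3 centre is kept.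

Step 6
Reactants: 9 (R)-3,7-dimethyloct-6-en-1-yne
Product: 10 methyl (R)-4,8-dimethylnon-7-en-2-ynoate
Conditions: n-BuLi, THF, −78 °C; ClCO2Me, −78 → 0 °C
Reagents that add atoms: methyl chloroformate, SMILES COC(Cl)=O
Why: Deprotonation of the terminal alkyne and C-acylation of the acetylide with the chloroformate gives the ynoate that supplies C8, C7 and the lactone carbonyl.

Step 7
Reactants: 10 methyl (R)-4,8-dimethylnon-7-en-2-ynoate
Product: 11 methyl (2E,4R)-4,8-dimethyl-2-(tributylstannyl)nona-2,7-dienoate
Conditions: Bu3SnH (slow addition), Pd(PPh3)4 (2 mol%), THF, 0 °C → rt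
Reagents that add atoms: tributyltin hydride, SMILES CCCC[SnH](CCCC)CCCC
Why: Palladium-catalysed hydrostannation of an alkynoate is a syn addition that puts tin on the α-carbon and hydrogen on the branched β-carbon, giving the (E)-α-stannyl enoate in which the side chain is cis to the ester.

Step 8
Reactants: 6 (2Z,4Z)-2-iodo-5-methyl-7-(trimethylsilyl)hepta-2,4-dien-6-yn-1-ol; 11 methyl (2E,4R)-4,8-dimethyl-2-(tributylstannyl)nona-2,7-dienoate
Product: 13 (3Z,4E)-3-[(2R)-2,6-dimethylhept-5-en-1-ylidene]-4-[(2Z)-3-methyl-5-(trimethylsilyl)pent-2-en-4-yn-1-ylidene]oxolan-2-one, via hydroxy ester 12 (not isolated)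
Conditions: Pd2(dba)3 (5 mol%), AsPh3 (40 mol%), CuI (20 mol%), NMP, rt → 40 °C; then camphorsulfonic acid (10 mol%), CH2Cl2, rt
Reagents that add atoms: none
Why: Stille coupling with CuI assistance joins C6 and C7 with retention at both alkenyl carbons, and the hydroxymethyl and ester groups, held on the same side of the new diene, lactonise under acid catalysis, which locks the C6–C7 bond s-cis.

Step 9
Reactants: 13 (3Z,4E)-3-[(2R)-2,6-dimethylhept-5-en-1-ylidene]-4-[(2Z)-3-methyl-5-(trimethylsilyl)pent-2-en-4-yn-1-ylidene]oxolan-2-one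
Product: 14 (3Z,4E)-3-[(2R)-2,6-dimethylhept-5-en-1-ylidene]-4-[(2Z)-3-methylpent-2-en-4-yn-1-ylidene]oxolan-2-one
Conditions: Bu4NF (1.1 equiv), AcOH (1.2 equiv), THF, 0 °C; product kept cold and used at once
Reagents that add atoms: none
Why: Fluoride-induced protodesilylation of the alkynylsilane, buffered with acetic acid so that the dialkylidene lactone sees no free base, uncovers the terminal alkyne.

Step 10
Reactants: 14 (3Z,4E)-3-[(2R)-2,6-dimethylhept-5-en-1-ylidene]-4-[(2Z)-3-methylpent-2-en-4-yn-1-ylidene]oxolan-2-one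
Product: 16 (1R,8S)-3-methyl-8-[(2R)-6-methylhept-5-en-2-yl]cycloocta-2,4,6-trien-1-yl acetate fused at C6–C7 to a but-2-enolide (CH2O on C6, C=O on C7), via tetraene 15 (not isolated)
Conditions: AcOH (2 equiv), Ru(η3-2-methylallyl)2(dppb) (5 mol%), toluene, argon, 45 → 60 °C until 15 is consumed
Reagents that add atoms: acetic acid, SMILES CC(=O)O
Why: The ruthenium vinylidene formed from the terminal alkyne is attacked at its α-carbon by acetate and gives the (Z)-enol acetate 15 (anti-Markovnikov addition of carboxylic acids to enynes); 15 has both inner alkenes cis along the chain and the lactone holds C6–C7 s-cis, so it coils into a helix and undergoes thermal conrotatory 8π electrocyclisation, the known behaviour of (Z,Z)-octa-1,3,5,7-tetraenes. The eight-membered ring closes by σ-bond formation between the helix termini C1 and C8, and the two exocyclic lactone alkenes become the endocyclic butenolide alkene C6=C7. C1 and C8 are set together: conrotation of the inward acetoxy group at C1 and the outward side chain at C8 places them cis. Their absolute sense follows the helix sense, which the (R) methine on C8 biases through 1,3-allylic strain: its C–H lies in the plane of C7=C8 toward the lactone carbonyl, and C1 should bond to the face carrying the methyl group, not the homoprenyl chain; this bias is expected to be modest and the (1S,8R) diastereomer is to be removed by chromatography. The step needs Z-selective ester addition, which the vinylidene pathway secures, and arrest at the cyclooctatriene, which is secured because a following 6π closure would place a quaternary sp3 carbon at C7 and break the butenolide conjugation.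

Step 11
Reactants: 16 (1R,8S)-cyclooctatriene acetate
Product: 17 (1R,4R,5S,8S)-4,5-methano derivative of 16 (cyclopropane on C4–C5, its CH2 cis to the acetoxy group and the side chain)
Conditions: CH2N2 (excess, Et2O), Pd(OAc)2 (5 mol%), CH2Cl2/Et2O, 0 °C
Reagents that add atoms: diazomethane, SMILES C=[N+]=[N-]
Why: Palladium-catalysed methylene transfer from diazomethane (cyclopropanation) takes 1,2-disubstituted alkenes and not tri- or tetrasubstituted ones, so only C4=C5 should react; the triene ring is a tub with the C1 and C8 substituents pseudo-equatorial, and the carbene should add to the open convex face of C4=C5, which is the face cis to both substituents (C4 and C5 set by substrate control).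

Step 12
Reactants: 17 cyclopropanated acetate
Product: 18 (1R,4R,5S,8S)-alcohol corresponding to 17 (C1–OH)
Conditions: K2CO3 (0.5 equiv), MeOH, 0 °C
Reagents that add atoms: none
Why: Base-catalysed transesterification with methanol removes the acetate and exposes the hydroxyl needed as a directing group, the butenolide being inert or reclosing under these conditions.

Step 13
Reactants: 18 allylic alcohol
Product: 19 (1R,3R,4S,5S,8S)-2,3-dihydro alcohol (C3 methyl trans to the C1 hydroxyl)
Conditions: H2 (55 bar), [Rh(nbd)(dppb)]BF4 (10 mol%), CH2Cl2, rt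
Reagents that add atoms: none
Why: Hydroxyl-directed homogeneous hydrogenation: the C1 hydroxyl binds the cationic rhodium and hydrogen is delivered to the C2=C3 face syn to it, which sets C3 with methyl trans to oxygen, while the undirected side-chain alkene and the tetrasubstituted butenolide alkene should react far more slowly and high pressure suppresses alkene isomerisation.

Step 14
Reactants: 19 saturated alcohol
Product: 20 target, (1R,3R,4S,5S,8S)-acetate
Conditions: Ac2O, pyridine, DMAP (cat.), CH2Cl2, 0 °C → rt
Reagents that add atoms: acetic anhydride, SMILES CC(=O)OC(C)=O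
Why: DMAP-catalysed acylation of the secondary alcohol restores the acetate without touching any stereocentre.

**Compound list**
1 | (Z)-3-methylpent-2-en-4-yn-1-ol | C#C/C(C)=C\CO | starting material
2 | (Z)-trimethyl{[3-methyl-5-(trimethylsilyl)pent-2-en-4-yn-1-yl]oxy}silane | C[Si](C)(C)C#C/C(C)=C\CO[Si](C)(C)C | intermediate
3 | (Z)-3-methyl-5-(trimethylsilyl)pent-2-en-4-yn-1-ol | C[Si](C)(C)C#C/C(C)=C\CO | intermediate
4 | (Z)-3-methyl-5-(trimethylsilyl)pent-2-en-4-ynal | C[Si](C)(C)C#C/C(C)=C\C=O | intermediate
5 | ethyl (2Z,4Z)-2-iodo-5-methyl-7-(trimethylsilyl)hepta-2,4-dien-6-ynoate | C[Si](C)(C)C#C/C(C)=C\C=C(/I)C(=O)OCC | intermediate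
6 | (2Z,4Z)-2-iodo-5-methyl-7-(trimethylsilyl)hepta-2,4-dien-6-yn-1-ol | C[Si](C)(C)C#C/C(C)=C\C=C(/I)CO | intermediate
7 | (R)-citronellal | O=CC[C@H](C)CCC=C(C)C | starting material
8 | (3R)-3,7-dimethylocta-1,6-dien-1-yl nonafluorobutane-1-sulfonate (E/Z mixture) | CC(C)=CCC[C@@H](C)C=COS(=O)(=O)C(F)(F)C(F)(F)C(F)(F)C(F)(F)F | intermediate
9 | (R)-3,7-dimethyloct-6-en-1-yne | C#C[C@H](C)CCC=C(C)C | intermediate
10 | methyl (R)-4,8-dimethylnon-7-en-2-ynoate | COC(=O)C#C[C@H](C)CCC=C(C)C | intermediate
11 | methyl (2E,4R)-4,8-dimethyl-2-(tributylstannyl)nona-2,7-dienoate | COC(=O)/C(=C\[C@H](C)CCC=C(C)C)[Sn](CCCC)(CCCC)CCCC | intermediate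
12 | methyl (2Z,4R)-2-[(2E,4Z)-1-hydroxy-5-methyl-7-(trimethylsilyl)hepta-2,4-dien-6-yn-2-yl]-4,8-dimethylnona-2,7-dienoate | COC(=O)/C(=C\[C@H](C)CCC=C(C)C)/C(CO)=C\C=C(C)/C#C[Si](C)(C)C | intermediate
13 | (3Z,4E)-3-[(2R)-2,6-dimethylhept-5-en-1-ylidene]-4-[(2Z)-3-methyl-5-(trimethylsilyl)pent-2-en-4-yn-1-ylidene]oxolan-2-one | C[Si](C)(C)C#C\C(C)=C/C=C1/COC(=O)/C1=C\[C@H](C)CCC=C(C)C | intermediate
14 | (3Z,4E)-3-[(2R)-2,6-dimethylhept-5-en-1-ylidene]-4-[(2Z)-3-methylpent-2-en-4-yn-1-ylidene]oxolan-2-one | C#C\C(C)=C/C=C1/COC(=O)/C1=C\[C@H](C)CCC=C(C)C | intermediate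
15 | (1Z,3Z)-5-{(3E,4Z)-4-[(2R)-2,6-dimethylhept-5-en-1-ylidene]-5-oxooxolan-3-ylidene}-3-methylpenta-1,3-dien-1-yl acetate (tetraene) | CC(=O)O/C=C\C(C)=C/C=C1/COC(=O)/C1=C\[C@H](C)CCC=C(C)C | intermediate
16 | (1R,8S)-3-methyl-8-[(2R)-6-methylhept-5-en-2-yl]cycloocta-2,4,6-trien-1-yl acetate fused at C6–C7 to a but-2-enolide | CC(=O)O[C@@H]1/C=C(C)\C=C/C2=C(C(=O)OC2)[C@@H]1[C@H](C)CCC=C(C)C | intermediate
17 | (1R,4R,5S,8S)-4,5-methano derivative of 16, CH2 cis to acetoxy and side chain | CC(=O)O[C@@H]1/C=C(C)\[C@@H]2C[C@@H]2C2=C(C(=O)OC2)[C@@H]1[C@H](C)CCC=C(C)C | intermediate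
18 | (1R,4R,5S,8S)-C1 alcohol corresponding to 17 | O[C@@H]1/C=C(C)\[C@@H]2C[C@@H]2C2=C(C(=O)OC2)[C@@H]1[C@H](C)CCC=C(C)C | intermediate
19 | (1R,3R,4S,5S,8S)-2,3-dihydro alcohol, C3 methyl trans to C1 hydroxyl | O[C@@H]1C[C@@H](C)[C@@H]2C[C@@H]2C2=C(C(=O)OC2)[C@@H]1[C@H](C)CCC=C(C)C | intermediate
20 | target, (1R,3R,4S,5S,8S)-acetate | CC(=O)O[C@@H]1C[C@@H](C)[C@@H]2C[C@@H]2C2=C(C(=O)OC2)[C@@H]1[C@H](C)CCC=C(C)C | target

**Totals**
Total step count: 14. Longest linear sequence: 11 steps (steps 1–4 and 8–14).

**Steps most likely to fail**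

1. Step 10 (key step). The ruthenium vinylidene may be intercepted by the neighbouring diene. The s-cis trienyne 14 may also undergo 6π closure at 45 °C before acetate is added, so that the tetraene never forms cleanly. Selection between the two helix senses may also be low.
Fallback, from 6 back to 16, with the cross-coupling placed last so that the enol acetate is made on a small, robust enyne:
- 6 is desilylated (K2CO3, MeOH, 0 °C) to (2Z,4Z)-2-iodo-5-methylhepta-2,4-dien-6-yn-1-ol F1.
- The same ruthenium-catalysed Z-selective addition of acetic acid (toluene, 45 °C) gives (1Z,3Z,5Z)-7-hydroxy-6-iodo-3-methylhepta-1,3,5-trien-1-yl acetate F2.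
- Stille coupling of F2 with 11 (Pd2(dba)3, AsPh3, CuI, NMP, rt) gives methyl (2Z,4R)-2-[(2E,4Z,6Z)-7-acetoxy-1-hydroxy-5-methylhepta-2,4,6-trien-2-yl]-4,8-dimethylnona-2,7-dienoate F3. The enol acetate is not an allylic ester, so zerovalent palladium should not ionise it.
- F3 is freed from palladium by filtration through silica and treated with camphorsulfonic acid (cat.) in CH2Cl2 at rt to 40 °C. Lactonisation gives 15, which closes to 16; if F3 closes first, lactonisation of the cis-disposed CH2OH and ester gives the same 16.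

2. Step 11. Carbene transfer may stall at the internal alkene, which is flanked by two substituted sp2 carbons. Zerovalent palladium would then have time to ionise the trienyl acetate, and methylene delivery to both faces is also possible.
Fallback, from 16 back to 18, with nucleophilic methylene transfer in place of carbene transfer:
- 16 is deacetylated first (K2CO3, MeOH, 0 °C) to the trienol F4, (1R,8S)-C1 alcohol corresponding to 16, which has no leaving group.
- F4 is treated with dimethylsulfoxonium methylide (Me3S(O)I, NaH, DMSO, rt; Corey–Chaykovsky reaction). The β-carbon C6 is fully substituted, so the ylide should add 1,6 at C4 and the resulting dienolate should close from C5 onto the CH2, as in the γ,δ-methylenation of β-blocked dienones.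
- Attack at C2 is disfavoured by the neighbouring alkoxide and by the tertiary closure site C3. The product is 18.

3. Step 8. Tin-to-palladium transfer from the hindered, electron-poor α-stannyl enoate may be slow and lead to protodestannylation and homocoupling. The C7=C8 geometry may also erode through a copper allenoate.
Fallback, from 10 and 6 back to 13, forming the C6–C7 bond within an ester tether (step 7 is then not needed):
- 10 is saponified (LiOH, THF/H2O, 0 °C) to (R)-4,8-dimethylnon-7-en-2-ynoic acid F5.
- F5 is esterified with 6 (DCC, DMAP, CH2Cl2, 0 °C) to (2Z,4Z)-2-iodo-5-methyl-7-(trimethylsilyl)hepta-2,4-dien-6-yn-1-yl (R)-4,8-dimethylnon-7-en-2-ynoate F6.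
- Reductive cyclisation (Pd(OAc)2, PPh3, HCO2Na, DMF, 60 °C) gives 13. Zerovalent palladium formed in the flask inserts into the C6–I bond, 5-exo-dig syn carbopalladation of the ynoate forms C6–C7, and formate reduces the C8–Pd bond with retention.
- Hydrogen on C8 therefore ends cis to C6 and the side chain cis to the carbonyl, and the C5=C6 geometry of 6 is kept.

**Further compounds**
F1 | step 10 | (2Z,4Z)-2-iodo-5-methylhepta-2,4-dien-6-yn-1-ol | C#C/C(C)=C\C=C(/I)CO
F2 | step 10 | (1Z,3Z,5Z)-7-hydroxy-6-iodo-3-methylhepta-1,3,5-trien-1-yl acetate | CC(=O)O/C=C\C(C)=C/C=C(\I)CO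
F3 | step 10 | methyl (2Z,4R)-2-[(2E,4Z,6Z)-7-acetoxy-1-hydroxy-5-methylhepta-2,4,6-trien-2-yl]-4,8-dimethylnona-2,7-dienoate | COC(=O)/C(=C\[C@H](C)CCC=C(C)C)/C(CO)=C\C=C(C)/C=C\OC(C)=O
F4 | step 11 | (1R,8S)-C1 alcohol corresponding to 16 (trienol) | O[C@@H]1/C=C(C)\C=C/C2=C(C(=O)OC2)[C@@H]1[C@H](C)CCC=C(C)C
F5 | step 8 | (R)-4,8-dimethylnon-7-en-2-ynoic acid | OC(=O)C#C[C@H](C)CCC=C(C)C
F6 | step 8 | (2Z,4Z)-2-iodo-5-methyl-7-(trimethylsilyl)hepta-2,4-dien-6-yn-1-yl (R)-4,8-dimethylnon-7-en-2-ynoate | C[Si](C)(C)C#C/C(C)=C\C=C(/I)COC(=O)C#C[C@H](C)CCC=C(C)C
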